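**Retrosynthetic overview**
- The target is geraldol (3,7,4'-trihydroxy-3'-methoxyflavone) carrying three O-sulfates. The sulfates go on last, by exhaustive O-sulfation of the free triol followed by H+ exchange.
- The triol comes from its 7,4'-dibenzyl ether by hydrogenolysis. Ring C (the pyranone) is the only ring built, by Algar–Flynn–Oyamada oxidative cyclisation of a 2'-hydroxychalcone, which closes O1–C2 and installs the 3-OH.
- The chalcone comes from the key C–C bond formation: an intermolecular Claisen–Schmidt aldol condensation of 4-O-benzylresacetophenone (ring A) with O-benzylvanillin (ring B).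
- Both fragments come from Williamson benzylation of 2,4-dihydroxyacetophenone and vanillin; rings A and B are bought.

Assumption: the target has no stereocentre or stereogenic axis, so it is a single achiral compound and no enantiocontrol is needed; it is made as the free tris(hydrogen sulfate) as drawn.

**Step 1**
Reactants: 1 2,4-dihydroxyacetophenone
Product: 2 1-[4-(benzyloxy)-2-hydroxyphenyl]ethan-1-one
Conditions: BnBr (1.05 equiv), K2CO3 (1.1 equiv), acetone, reflux, 8 h
Reagents that add atoms: benzyl bromide, BrCc1ccccc1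
Why: Williamson ether synthesis in which the 2-OH is tied up in a hydrogen bond to the acetyl carbonyl, so the mild base alkylates only the 4-OH; no stereocentre is formed.

**Step 2**
Reactants: 3 vanillin (4-hydroxy-3-methoxybenzaldehyde)
Product: 4 4-(benzyloxy)-3-methoxybenzaldehyde
Conditions: BnBr (1.1 equiv), K2CO3 (1.5 equiv), DMF, 60 °C, 4 h
Reagents that add atoms: benzyl bromide, BrCc1ccccc1
Why: Williamson ether synthesis of the only phenol present, which proceeds cleanly and leaves the aldehyde untouched; no stereocentre is formed.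

**Step 3**
Reactants: 2 1-[4-(benzyloxy)-2-hydroxyphenyl]ethan-1-one; 4 4-(benzyloxy)-3-methoxybenzaldehyde
Product: 6 (E)-1-[4-(benzyloxy)-2-hydroxyphenyl]-3-[4-(benzyloxy)-3-methoxyphenyl]prop-2-en-1-one, via racemic β-hydroxy ketone aldol adduct 5 (not isolated)
Conditions: KOH (50% aq, 10 equiv), EtOH, rt, 48 h; then ice, 2 M HCl
Reagents that add atoms: none
Why: Claisen–Schmidt crossed aldol condensation in which the ketone enolate adds to the non-enolisable aldehyde and E1cB dehydration gives the thermodynamically favoured E-enone, erasing the transient carbinol centre of 5 so that no stereocentre remains.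

**Step 4**
Reactants: 6 (E)-1-[4-(benzyloxy)-2-hydroxyphenyl]-3-[4-(benzyloxy)-3-methoxyphenyl]prop-2-en-1-one
Product: 8 7-(benzyloxy)-2-[4-(benzyloxy)-3-methoxyphenyl]-3-hydroxy-4H-chromen-4-one, via racemic trans-dihydroflavonol 7 (not isolated)
Conditions: 30% aq H2O2 (6 equiv), 2 M aq NaOH (6 equiv), MeOH/THF, 0 °C to rt, 6 h; then 2 M HCl
Reagents that add atoms: hydrogen peroxide, OO
Why: Algar–Flynn–Oyamada oxidation in which phenoxide oxa-Michael ring closure and enolate hydroxylation give dihydroflavonol 7, which alkaline peroxide dehydrogenates to the flavonol; the missing 6'-substituent favours flavonol over aurone, and the two transient stereocentres of 7 are erased.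

**Step 5**
Reactants: 8 7-(benzyloxy)-2-[4-(benzyloxy)-3-methoxyphenyl]-3-hydroxy-4H-chromen-4-one
Product: 9 3,7-dihydroxy-2-(4-hydroxy-3-methoxyphenyl)-4H-chromen-4-one (geraldol)
Conditions: H2 (1 atm), 10% Pd/C, THF/MeOH 1:1, rt, 6 h
Reagents that add atoms: none
Why: Catalytic hydrogenolysis cleaves both aryl benzyl ethers, while the fully conjugated 3-hydroxychromone and the methyl ether are inert at 1 atm; no stereocentre is formed.

**Step 6**
Reactants: 9 3,7-dihydroxy-2-(4-hydroxy-3-methoxyphenyl)-4H-chromen-4-one (geraldol)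
Product: 11 2-[3-methoxy-4-(sulfooxy)phenyl]-4-oxo-4H-chromene-3,7-diyl bis(hydrogen sulfate), via tris(pyridinium) trisulfate salt 10 (not isolated)
Conditions: SO3·pyridine (15 equiv), pyridine, 60 °C, 16 h; MeOH/H2O quench, Sephadex G-10 (H2O); then sulfonic acid cation-exchange resin (H+ form), H2O, 4 °C; freeze-dry
Reagents that add atoms: sulfur trioxide–pyridine complex, O=S(=O)([O-])[n+]1ccccc1
Why: Exhaustive O-sulfation (sulfuryl transfer from the amine–SO3 complex) is driven by excess reagent and heat so that even the carbonyl-chelated 3-OH reacts, and cold H+ exchange replaces pyridinium by protons to give the tris(hydrogen sulfate); no stereocentre is formed.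

**Compound list**
1 | 2,4-dihydroxyacetophenone | CC(=O)c1ccc(O)cc1O | starting material
2 | 1-[4-(benzyloxy)-2-hydroxyphenyl]ethan-1-one | CC(=O)c1ccc(OCc2ccccc2)cc1O | intermediate
3 | vanillin (4-hydroxy-3-methoxybenzaldehyde) | COc1cc(C=O)ccc1O | starting material
4 | 4-(benzyloxy)-3-methoxybenzaldehyde | COc1cc(C=O)ccc1OCc1ccccc1 | intermediate
5 | 1-[4-(benzyloxy)-2-hydroxyphenyl]-3-[4-(benzyloxy)-3-methoxyphenyl]-3-hydroxypropan-1-one (racemic aldol adduct, not isolated) | COc1cc(C(O)CC(=O)c2ccc(OCc3ccccc3)cc2O)ccc1OCc1ccccc1 | intermediate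
6 | (E)-1-[4-(benzyloxy)-2-hydroxyphenyl]-3-[4-(benzyloxy)-3-methoxyphenyl]prop-2-en-1-one | COc1cc(/C=C/C(=O)c2ccc(OCc3ccccc3)cc2O)ccc1OCc1ccccc1 | intermediate
7 | trans-7-(benzyloxy)-2-[4-(benzyloxy)-3-methoxyphenyl]-3-hydroxychroman-4-one (racemic, one enantiomer drawn, not isolated) | COc1cc([C@H]2Oc3cc(OCc4ccccc4)ccc3C(=O)[C@@H]2O)ccc1OCc1ccccc1 | intermediate
8 | 7-(benzyloxy)-2-[4-(benzyloxy)-3-methoxyphenyl]-3-hydroxy-4H-chromen-4-one | COc1cc(-c2oc3cc(OCc4ccccc4)ccc3c(=O)c2O)ccc1OCc1ccccc1 | intermediate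
9 | 3,7-dihydroxy-2-(4-hydroxy-3-methoxyphenyl)-4H-chromen-4-one (geraldol) | COc1cc(-c2oc3cc(O)ccc3c(=O)c2O)ccc1O | intermediate
10 | tris(pyridinium) 2-(3-methoxy-4-sulfonatooxyphenyl)-4-oxo-4H-chromene-3,7-diyl bis(sulfate) (not isolated) | COc1cc(-c2oc3cc(OS(=O)(=O)[O-])ccc3c(=O)c2OS(=O)(=O)[O-])ccc1OS(=O)(=O)[O-].c1cc[nH+]cc1.c1cc[nH+]cc1.c1cc[nH+]cc1 | intermediate
11 | 2-[3-methoxy-4-(sulfooxy)phenyl]-4-oxo-4H-chromene-3,7-diyl bis(hydrogen sulfate) (geraldol 3,7,4'-tris-O-sulfate, achiral) | COc1cc(-c2oc3cc(OS(=O)(=O)O)ccc3c(=O)c2OS(=O)(=O)O)ccc1OS(=O)(=O)O | target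

**Step count and risks**
Total step count: 6. Longest linear sequence: 5 steps (step 1, then steps 3, 4, 5, 6; step 2 is the side branch).

The three steps most likely to fail, in route order:

Step 3 (Claisen–Schmidt condensation). The phenoxide of 2 slows enolisation of the ketone, so the condensation can stall or give flavanone and Cannizzaro by-products. The fallback sets out from 2 and masks the chelated phenol first. NaH and MOMCl in DMF at 0 °C give 1-[4-(benzyloxy)-2-(methoxymethoxy)phenyl]ethan-1-one F1. F1 condenses with 4 (KOH, EtOH, rt) through the aldol adduct 1-[4-(benzyloxy)-2-(methoxymethoxy)phenyl]-3-[4-(benzyloxy)-3-methoxyphenyl]-3-hydroxypropan-1-one F2, which is not isolated, to give (E)-1-[4-(benzyloxy)-2-(methoxymethoxy)phenyl]-3-[4-(benzyloxy)-3-methoxyphenyl]prop-2-en-1-one F3. HCl in MeOH/THF at 40 °C removes the acetal, and the fallback comes back to the route at 6.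

Step 4 (Algar–Flynn–Oyamada oxidation). Aurone formation, arrest at dihydroflavonol 7 or oxidative degradation can lower the yield. The fallback sets out from 6 and separates ring closure from C3 oxygenation. Catalytic I2 in DMSO at 130 °C gives 7-(benzyloxy)-2-[4-(benzyloxy)-3-methoxyphenyl]-4H-chromen-4-one F4. Dimethyldioxirane in acetone/CH2Cl2 at 0 °C converts F4 into the racemic 2,3-epoxide 7-(benzyloxy)-2-[4-(benzyloxy)-3-methoxyphenyl]-2,3-epoxychroman-4-one F5. Catalytic p-TsOH in CH2Cl2 opens F5 to the 3-hydroxyflavone, and the fallback comes back to the route at 8.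

Step 6 (trisulfation and acid liberation). The chelated 3-OH may sulfate incompletely, the resulting polyanion mixtures are hard to separate, and the free acid hydrolyses easily. It must be kept cold, freeze-dried at once and stored dry. The fallback sets out from 9 and uses protected sulfate diesters that can be purified on silica. 2,2,2-Trichloroethyl chlorosulfate (ClS(=O)(=O)OCC(Cl)(Cl)Cl) with NEt3 and DMAP in THF, 0 °C to rt, gives 2-{3-methoxy-4-[(2,2,2-trichloroethoxy)sulfonyloxy]phenyl}-4-oxo-4H-chromene-3,7-diyl bis(2,2,2-trichloroethyl sulfate) F6. Zn dust and HCO2NH4 in MeOH at rt cleave the three trichloroethyl groups to give triammonium 2-(3-methoxy-4-sulfonatooxyphenyl)-4-oxo-4H-chromene-3,7-diyl bis(sulfate) F7. Cold H+ exchange of F7 comes back to the route at 11.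

**Further compounds**
F1 | step 3 | 1-[4-(benzyloxy)-2-(methoxymethoxy)phenyl]ethan-1-one | CC(=O)c1ccc(OCc2ccccc2)cc1OCOC
F2 | step 3 | 1-[4-(benzyloxy)-2-(methoxymethoxy)phenyl]-3-[4-(benzyloxy)-3-methoxyphenyl]-3-hydroxypropan-1-one (racemic, not isolated) | COCOc1cc(OCc2ccccc2)ccc1C(=O)CC(O)c1ccc(OCc2ccccc2)c(OC)c1
F3 | step 3 | (E)-1-[4-(benzyloxy)-2-(methoxymethoxy)phenyl]-3-[4-(benzyloxy)-3-methoxyphenyl]prop-2-en-1-one | COCOc1cc(OCc2ccccc2)ccc1C(=O)/C=C/c1ccc(OCc2ccccc2)c(OC)c1
F4 | step 4 | 7-(benzyloxy)-2-[4-(benzyloxy)-3-methoxyphenyl]-4H-chromen-4-one | COc1cc(-c2cc(=O)c3ccc(OCc4ccccc4)cc3o2)ccc1OCc1ccccc1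
F5 | step 4 | 7-(benzyloxy)-2-[4-(benzyloxy)-3-methoxyphenyl]-2,3-epoxychroman-4-one (racemic, cis-fused, one enantiomer drawn) | COc1cc([C@]23Oc4cc(OCc5ccccc5)ccc4C(=O)[C@H]2O3)ccc1OCc1ccccc1
F6 | step 6 | 2-{3-methoxy-4-[(2,2,2-trichloroethoxy)sulfonyloxy]phenyl}-4-oxo-4H-chromene-3,7-diyl bis(2,2,2-trichloroethyl sulfate) | COc1cc(-c2oc3cc(OS(=O)(=O)OCC(Cl)(Cl)Cl)ccc3c(=O)c2OS(=O)(=O)OCC(Cl)(Cl)Cl)ccc1OS(=O)(=O)OCC(Cl)(Cl)Cl
F7 | step 6 | triammonium 2-(3-methoxy-4-sulfonatooxyphenyl)-4-oxo-4H-chromene-3,7-diyl bis(sulfate) | COc1cc(-c2oc3cc(OS(=O)(=O)[O-])ccc3c(=O)c2OS(=O)(=O)[O-])ccc1OS(=O)(=O)[O-].[NH4+].[NH4+].[NH4+]
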